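The isoxazolidine ring (N1–O2–C3–C3a–C6a) is traced back to a ring lacking O2: the azetidine (N–C3–C3a–C6a) of a cis-fused 6-azabicyclo[3.2.0]heptane in which C3 carries the future octyl chain as a 1-alkynyl group. N-Oxidation of this amine should trigger a strain-driven [1,2]-Meisenheimer shift that inserts oxygen into the propargylic N–C3 bond with retention, enlarging the four-membered ring to the N–O five-membered ring in one operation. C3a and C6a come from an enantiopure cyclopentane-fused β-lactam; C3 is set by a reagent-controlled ynone reduction and an invertive azetidine closure. Diimide saturation of the alkynes then gives the target.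

Key step: step 9

Remark on numbering: the target is numbered N1, O2, C3, C3a, C4–C6, C6a (hexahydro-1H-cyclopenta[c]isoxazole); in the 6-azabicyclo[3.2.0]heptanes C7, C1 and C5 correspond to C3, C3a and C6a.
Assumption: (1S,5R)-6-azabicyclo[3.2.0]heptan-7-one, the enantiopure β-lactam of cis-2-aminocyclopentanecarboxylic acid, is taken as a purchasable building block.

Step 1
Reactants: 1 3-bromopyridine; 2 octa-1,7-diyne
Product: 3 3-(octa-1,7-diyn-1-yl)pyridine
Conditions: PdCl2(PPh3)2 (2 mol %), CuI (4 mol %), Et3N, 2 (5 equiv), 50 °C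
Reagents that add atoms: none
Why: Sonogashira coupling of the aryl bromide with one terminus of the diyne, with the large excess of the volatile diyne suppressing double arylation, should give the mono-coupled product that keeps a terminal C–H for step 4.

Step 2
Reactants: 4 3-methylpyridine; 5 1,11-dibromoundecane
Product: 7 3-(12-bromododecyl)pyridine, via 3-picolyllithium 6 (not isolated)
Conditions: LiN(iPr)2, THF, −78 °C; then 5 (3 equiv), −78 → 0 °C
Reagents that add atoms: none
Why: Lateral lithiation of 3-picoline followed by SN2 alkylation with an excess of the dibromide should give the mono-alkylated ω-bromide, which is to be used promptly to avoid self-quaternisation.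

Step 3
Reactants: 8 (1S,5R)-6-azabicyclo[3.2.0]heptan-7-one
Product: 9 tert-butyl (1S,5R)-7-oxo-6-azabicyclo[3.2.0]heptane-6-carboxylate
Conditions: Boc2O, DMAP (cat.), MeCN, rt
Reagents that add atoms: di-tert-butyl dicarbonate (Boc2O), CC(C)(C)OC(=O)OC(=O)OC(C)(C)C
Why: N-Acylation of the lactam nitrogen (DMAP-catalysed carbamoylation) activates the strained lactam carbonyl for nucleophilic ring opening and leaves both stereocentres untouched.

Step 4
Reactants: 3 3-(octa-1,7-diyn-1-yl)pyridine; 9 tert-butyl (1S,5R)-7-oxo-6-azabicyclo[3.2.0]heptane-6-carboxylate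
Product: 11 tert-butyl N-[(1R,2S)-2-[9-(pyridin-3-yl)nona-2,8-diynoyl]cyclopentyl]carbamate, via lithium acetylide 10 (not isolated)
Conditions: 3, n-BuLi (1.0 equiv), THF, −78 °C; then 9, −78 °C; AcOH quench at −78 °C
Reagents that add atoms: none
Why: Acetylide addition to the activated β-lactam carbonyl followed by collapse of the tetrahedral intermediate to the carbamate anion (nucleophilic ring opening of an N-Boc lactam) should give the cis β-amino ynone, with the cold acidic quench guarding the epimerisable α-centre.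

Step 5
Reactants: 11 tert-butyl N-[(1R,2S)-2-[9-(pyridin-3-yl)nona-2,8-diynoyl]cyclopentyl]carbamate
Product: 12 tert-butyl N-[(1R,2S)-2-[(1S)-1-hydroxy-9-(pyridin-3-yl)nona-2,8-diyn-1-yl]cyclopentyl]carbamate
Conditions: Ru[(S,S)-TsDPEN](p-cymene) (1 mol %; TsDPEN = N-tosyl-1,2-diphenylethylenediamine), iPrOH, rt
Reagents that add atoms: none
Why: Noyori asymmetric transfer hydrogenation of the ynone under base-free conditions is expected to set the carbinol centre as S by catalyst control (the alkynyl group playing the role of the aryl group of aryl ketones), without touching the alkynes or the α-stereocentre; the (R,R)-complex would be used if the sense of induction proved opposite.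

Step 6
Reactants: 12 tert-butyl N-[(1R,2S)-2-[(1S)-1-hydroxy-9-(pyridin-3-yl)nona-2,8-diyn-1-yl]cyclopentyl]carbamate
Product: 13 (1S)-1-[(1S,2R)-2-(tert-butoxycarbonylamino)cyclopentyl]-9-(pyridin-3-yl)nona-2,8-diyn-1-yl methanesulfonate
Conditions: MsCl, Et3N, CH2Cl2, −20 °C
Reagents that add atoms: methanesulfonyl chloride (MsCl), CS(=O)(=O)Cl
Why: O-Sulfonylation of the secondary propargylic alcohol proceeds with retention at carbon and should be chemoselective because the carbamate N–H is not nucleophilic under these conditions.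

Step 7
Reactants: 13 (1S)-1-[(1S,2R)-2-(tert-butoxycarbonylamino)cyclopentyl]-9-(pyridin-3-yl)nona-2,8-diyn-1-yl methanesulfonate
Product: 15 (1S,5R,7R)-7-[8-(pyridin-3-yl)octa-1,7-diyn-1-yl]-6-azabicyclo[3.2.0]heptane, via amino mesylate 14 (not isolated)
Conditions: TFA, CH2Cl2, 0 °C; evaporation; then K2CO3, MeCN (0.01 M), 60 °C
Reagents that add atoms: none
Why: Acidolysis of the Boc group and neutralisation at high dilution should let the cis-disposed primary amine displace the activated propargylic mesylate in a 4-exo-tet SN2 cyclisation with inversion, so the (S)-mesylate gives the (7R)-azetidine with all three ring hydrogens cis, an SN2′ course being geometrically excluded.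

Step 8
Reactants: 15 (1S,5R,7R)-7-[8-(pyridin-3-yl)octa-1,7-diyn-1-yl]-6-azabicyclo[3.2.0]heptane; 7 3-(12-bromododecyl)pyridine
Product: 16 (1S,5R,7R)-6-[12-(pyridin-3-yl)dodecyl]-7-[8-(pyridin-3-yl)octa-1,7-diyn-1-yl]-6-azabicyclo[3.2.0]heptane
Conditions: K2CO3, MeCN, 60 °C, 7 (1.0 equiv)
Reagents that add atoms: none
Why: SN2 N-alkylation of the secondary azetidine nitrogen, a far better nucleophile than the pyridine nitrogens, with the primary bromide should give the tertiary amine, one equivalent of bromide limiting quaternisation.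

Step 9
Reactants: 16 (1S,5R,7R)-6-[12-(pyridin-3-yl)dodecyl]-7-[8-(pyridin-3-yl)octa-1,7-diyn-1-yl]-6-azabicyclo[3.2.0]heptane
Product: 18 (3R,3aS,6aR)-1-[12-(pyridin-3-yl)dodecyl]-3-[8-(pyridin-3-yl)octa-1,7-diyn-1-yl]hexahydro-1H-cyclopenta[c]isoxazole, via azetidine N-oxide 17 (not isolated)
Conditions: mCPBA (1.0 equiv), CH2Cl2, −78 → 0 °C; aq NaHCO3 wash; then CH2Cl2, 25 → 40 °C
Reagents that add atoms: 3-chloroperoxybenzoic acid (mCPBA), O=C(OO)c1cccc(Cl)c1
Why: The peracid should oxidise the most nucleophilic nitrogen, the tertiary azetidine N, far faster than either pyridine, and the strained N-oxide 17 is expected to rearrange on warming by homolysis of the propargylic N–C bond to a tethered nitroxide/propargyl radical pair that recombines at oxygen. This is a [1,2]-Meisenheimer rearrangement, the known ring expansion of azetidine N-oxides to isoxazolidines, driven by release of the four-membered-ring strain. The only ring closed is the isoxazolidine, by O–C3 bond formation within the tethered pair (ring enlargement through insertion of O into N–C3, five-membered closure), while the cyclopentane and the cis C3a–C6a fusion are never broken. C3 is the one stereocentre at stake and should be formed with retention, because the C3a–C6a tether holds the oxygen on the face from which nitrogen departs and collapse of the singlet pair is expected to outrun rotation about C3–C3a, so its configuration is relayed from C7 of 16 (the N-oxide nitrogen is a transient centre of no consequence). Regioselectivity for N–C3 over N–C6a or N–CH2 cleavage is secured by the alkyne, which makes C3 the only propargylic, radical-stabilised carbon, and the competing [2,3]-shift through the triple bond would have to deliver a seven-membered cyclic allene and is not expected. Chemoselectivity requires one equivalent of peracid at low temperature, which the alkynes and pyridines should survive.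

Step 10
Reactants: 18 (3R,3aS,6aR)-1-[12-(pyridin-3-yl)dodecyl]-3-[8-(pyridin-3-yl)octa-1,7-diyn-1-yl]hexahydro-1H-cyclopenta[c]isoxazole
Product: 20 (3S,3aS,6aR)-1-[12-(pyridin-3-yl)dodecyl]-3-[8-(pyridin-3-yl)octyl]hexahydro-1H-cyclopenta[c]isoxazole, via bis-cis-diene 19 (not isolated)
Conditions: TsNHNH2 (20 equiv, in portions), NaOAc (20 equiv), DME/H2O (1:1), 85 °C
Reagents that add atoms: none
Why: Diimide generated in the flask transfers H2 concertedly and syn to nonpolar C–C multiple bonds only, so both alkynes should be saturated through the cis-alkenes while the N–O bond, the propargylic/allylic C–O bond and the pyridine rings stay intact, the C3 descriptor changing from R to S solely through the change in CIP priorities.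

Compound list
1 | 3-bromopyridine | Brc1cccnc1 | starting material
2 | octa-1,7-diyne | C#CCCCCC#C | starting material
3 | 3-(octa-1,7-diyn-1-yl)pyridine | C#CCCCCC#Cc1cccnc1 | intermediate
4 | 3-methylpyridine | Cc1cccnc1 | starting material
5 | 1,11-dibromoundecane | BrCCCCCCCCCCCBr | starting material
6 | 3-picolyllithium (formed in the flask) | [Li]Cc1cccnc1 | intermediate
7 | 3-(12-bromododecyl)pyridine | BrCCCCCCCCCCCCc1cccnc1 | intermediate
8 | (1S,5R)-6-azabicyclo[3.2.0]heptan-7-one | N1C(=O)[C@H]2CCC[C@H]21 | starting material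
9 | tert-butyl (1S,5R)-7-oxo-6-azabicyclo[3.2.0]heptane-6-carboxylate | CC(C)(C)OC(=O)N1C(=O)[C@H]2CCC[C@H]21 | intermediate
10 | lithium acetylide of 3, [8-(pyridin-3-yl)octa-1,7-diyn-1-yl]lithium (formed in the flask) | [Li]C#CCCCCC#Cc1cccnc1 | intermediate
11 | tert-butyl N-[(1R,2S)-2-[9-(pyridin-3-yl)nona-2,8-diynoyl]cyclopentyl]carbamate | O=C(C#CCCCCC#Cc1cccnc1)[C@H]2CCC[C@H]2NC(=O)OC(C)(C)C | intermediate
12 | tert-butyl N-[(1R,2S)-2-[(1S)-1-hydroxy-9-(pyridin-3-yl)nona-2,8-diyn-1-yl]cyclopentyl]carbamate | O[C@H](C#CCCCCC#Cc1cccnc1)[C@H]2CCC[C@H]2NC(=O)OC(C)(C)C | intermediate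
13 | (1S)-1-[(1S,2R)-2-(tert-butoxycarbonylamino)cyclopentyl]-9-(pyridin-3-yl)nona-2,8-diyn-1-yl methanesulfonate | CS(=O)(=O)O[C@H](C#CCCCCC#Cc1cccnc1)[C@H]2CCC[C@H]2NC(=O)OC(C)(C)C | intermediate
14 | (1S)-1-[(1S,2R)-2-aminocyclopentyl]-9-(pyridin-3-yl)nona-2,8-diyn-1-yl methanesulfonate (formed in the flask as its trifluoroacetate salt, shown as free base) | CS(=O)(=O)O[C@H](C#CCCCCC#Cc1cccnc1)[C@H]2CCC[C@H]2N | intermediate
15 | (1S,5R,7R)-7-[8-(pyridin-3-yl)octa-1,7-diyn-1-yl]-6-azabicyclo[3.2.0]heptane (H-1, H-5, H-7 all cis) | N1[C@@H](C#CCCCCC#Cc3cccnc3)[C@H]2CCC[C@H]21 | intermediate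
16 | (1S,5R,7R)-6-[12-(pyridin-3-yl)dodecyl]-7-[8-(pyridin-3-yl)octa-1,7-diyn-1-yl]-6-azabicyclo[3.2.0]heptane | c1cncc(CCCCCCCCCCCCN2[C@@H](C#CCCCCC#Cc3cccnc3)[C@H]3CCC[C@H]32)c1 | intermediate
17 | (1S,5R,7R)-6-[12-(pyridin-3-yl)dodecyl]-7-[8-(pyridin-3-yl)octa-1,7-diyn-1-yl]-6-azabicyclo[3.2.0]heptane 6-oxide (configuration at N not defined; formed in the flask) | c1cncc(CCCCCCCCCCCC[N+]2([O-])[C@@H](C#CCCCCC#Cc3cccnc3)[C@H]3CCC[C@H]32)c1 | intermediate
18 | (3R,3aS,6aR)-1-[12-(pyridin-3-yl)dodecyl]-3-[8-(pyridin-3-yl)octa-1,7-diyn-1-yl]hexahydro-1H-cyclopenta[c]isoxazole (H-3, H-3a, H-6a all cis) | c1cncc(CCCCCCCCCCCCN2O[C@@H](C#CCCCCC#Cc3cccnc3)[C@H]3CCC[C@H]32)c1 | intermediate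
19 | (3S,3aS,6aR)-1-[12-(pyridin-3-yl)dodecyl]-3-[(1Z,7Z)-8-(pyridin-3-yl)octa-1,7-dien-1-yl]hexahydro-1H-cyclopenta[c]isoxazole (formed in the flask) | c1cncc(CCCCCCCCCCCCN2O[C@@H](/C=C\CCCC/C=C\c3cccnc3)[C@H]3CCC[C@H]32)c1 | intermediate
20 | (3S,3aS,6aR)-1-[12-(pyridin-3-yl)dodecyl]-3-[8-(pyridin-3-yl)octyl]hexahydro-1H-cyclopenta[c]isoxazole (H-3, H-3a, H-6a all cis) | c1cncc(CCCCCCCCCCCCN2O[C@@H](CCCCCCCCc3cccnc3)[C@H]3CCC[C@H]32)c1 | target

Total step count: 10
Longest linear sequence: 8 steps (steps 3–10 from lactam 8; equally steps 1 and 4–10 from 3-bromopyridine)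

Steps most likely to fail

1. Step 9. What may go wrong: rotation about C3–C3a inside the radical pair before recombination, which would erode the C3 configuration towards the exo epimer; or partial cleavage of the N–C6a bond or over-oxidation of a pyridine. Fallback (ionic N–O–C3 construction by known chemistry), setting out from alcohol 12 and returning at 18: Boc removal (TFA, CH2Cl2, 0 °C, basic work-up) should give (1S)-1-[(1S,2R)-2-aminocyclopentyl]-9-(pyridin-3-yl)nona-2,8-diyn-1-ol F1. Mono-N-alkylation with bromide 7 (K2CO3, MeCN, amine in excess) should give (1S)-9-(pyridin-3-yl)-1-[(1S,2R)-2-{[12-(pyridin-3-yl)dodecyl]amino}cyclopentyl]nona-2,8-diyn-1-ol F2. Oxidation of the secondary amine with dibenzoyl peroxide (K2HPO4, DMF, rt) should give O-benzoyl-N-[(1R,2S)-2-[(1S)-1-hydroxy-9-(pyridin-3-yl)nona-2,8-diyn-1-yl]cyclopentyl]-N-[12-(pyridin-3-yl)dodecyl]hydroxylamine F3. Mesylation (MsCl, Et3N, CH2Cl2, −20 °C) should give the methanesulfonate of F3, (1S)-1-[(1S,2R)-2-{(benzoyloxy)[12-(pyridin-3-yl)dodecyl]amino}cyclopentyl]-9-(pyridin-3-yl)nona-2,8-diyn-1-yl methanesulfonate F4. Methanolysis of the benzoate (K2CO3, MeOH, 0 °C → rt) should free the N-hydroxy amine mesylate (1S)-1-[(1S,2R)-2-{hydroxy[12-(pyridin-3-yl)dodecyl]amino}cyclopentyl]-9-(pyridin-3-yl)nona-2,8-diyn-1-yl methanesulfonate F5 (not isolated), whose oxygen should displace the mesylate by 5-exo-tet SN2 with inversion to give 18.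

2. Step 7. What may go wrong: slow 4-exo-tet closure of the neutral primary amine, leaving time for elimination of the propargylic mesylate to an enyne or for intermolecular N-alkylation. Fallback (sulfonamide-anion cyclisation), setting out from amino mesylate 14 (generated from 13 with TFA as in step 7) and returning at 15: the salt is neutralised in the presence of 2-nitrobenzenesulfonyl chloride (iPr2NEt, CH2Cl2, 0 °C), where N-sulfonylation should outrun cyclisation, to give (1S)-1-[(1S,2R)-2-(2-nitrobenzenesulfonamido)cyclopentyl]-9-(pyridin-3-yl)nona-2,8-diyn-1-yl methanesulfonate F6. Cs2CO3 in DMF at rt should then close the ring through the sulfonamide anion (4-exo-tet SN2, inversion) to (1S,5R,7R)-6-(2-nitrobenzenesulfonyl)-7-[8-(pyridin-3-yl)octa-1,7-diyn-1-yl]-6-azabicyclo[3.2.0]heptane F7. Thiolate cleavage of the sulfonamide (PhSH, K2CO3, MeCN, rt) should give 15.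

3. Step 10. What may go wrong: stalling of the diimide reduction at the alkene stage for the two internal triple bonds, with thermal degradation on prolonged heating. Fallback (staged catalytic hydrogenation), setting out from 18 and returning at 20: semi-hydrogenation with H2 (1 atm) over Pd on CaCO3 poisoned with Pb(OAc)2 and quinoline in EtOAc should give the bis-cis-diene 19, this time isolated, and homogeneous hydrogenation with H2 (1 atm) and RhCl(PPh3)3 in benzene/EtOH, which does not hydrogenolyse N–O or C–O bonds, should saturate the two cis-alkenes to 20. This fallback makes no compound outside the compound list (F0).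

Further compounds
F1 | step 9 | (1S)-1-[(1S,2R)-2-aminocyclopentyl]-9-(pyridin-3-yl)nona-2,8-diyn-1-ol | O[C@H](C#CCCCCC#Cc1cccnc1)[C@H]2CCC[C@H]2N
F2 | step 9 | (1S)-9-(pyridin-3-yl)-1-[(1S,2R)-2-{[12-(pyridin-3-yl)dodecyl]amino}cyclopentyl]nona-2,8-diyn-1-ol | O[C@H](C#CCCCCC#Cc1cccnc1)[C@H]2CCC[C@H]2NCCCCCCCCCCCCc1cccnc1
F3 | step 9 | O-benzoyl-N-[(1R,2S)-2-[(1S)-1-hydroxy-9-(pyridin-3-yl)nona-2,8-diyn-1-yl]cyclopentyl]-N-[12-(pyridin-3-yl)dodecyl]hydroxylamine | O[C@H](C#CCCCCC#Cc1cccnc1)[C@H]2CCC[C@H]2N(OC(=O)c1ccccc1)CCCCCCCCCCCCc1cccnc1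
F4 | step 9 | (1S)-1-[(1S,2R)-2-{(benzoyloxy)[12-(pyridin-3-yl)dodecyl]amino}cyclopentyl]-9-(pyridin-3-yl)nona-2,8-diyn-1-yl methanesulfonate | CS(=O)(=O)O[C@H](C#CCCCCC#Cc1cccnc1)[C@H]2CCC[C@H]2N(OC(=O)c1ccccc1)CCCCCCCCCCCCc1cccnc1
F5 | step 9 | (1S)-1-[(1S,2R)-2-{hydroxy[12-(pyridin-3-yl)dodecyl]amino}cyclopentyl]-9-(pyridin-3-yl)nona-2,8-diyn-1-yl methanesulfonate | CS(=O)(=O)O[C@H](C#CCCCCC#Cc1cccnc1)[C@H]2CCC[C@H]2N(O)CCCCCCCCCCCCc1cccnc1
F6 | step 7 | (1S)-1-[(1S,2R)-2-(2-nitrobenzenesulfonamido)cyclopentyl]-9-(pyridin-3-yl)nona-2,8-diyn-1-yl methanesulfonate | CS(=O)(=O)O[C@H](C#CCCCCC#Cc1cccnc1)[C@H]2CCC[C@H]2NS(=O)(=O)c1ccccc1[N+](=O)[O-]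
F7 | step 7 | (1S,5R,7R)-6-(2-nitrobenzenesulfonyl)-7-[8-(pyridin-3-yl)octa-1,7-diyn-1-yl]-6-azabicyclo[3.2.0]heptane | O=S(=O)(c1ccccc1[N+](=O)[O-])N1[C@@H](C#CCCCCC#Cc3cccnc3)[C@H]2CCC[C@H]21
F0 | step 10 | none | none
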